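**Retrosynthetic overview**

1. Labels: tetrahydrofuran O1, C2 (aryl), C3, C4, C5; C3a is the CH2OH carbon on C3 and C4a the ArCH(OH) carbon on C4. The strategy rests on C5 being a bare methylene held only between O1 and C4, beside a C4a carbinol that is benzylic to a p-oxygenated ring and cis to C3a. C5 can therefore be a formaldehyde carbon delivered as an O1=CH2 oxocarbenium ion to an (E)-styrene C4=C4a, and the C4a oxygen can arrive from a C3a carboxyl group.
2. Target 23 ⇐ cis-fused bicyclic γ-lactone 20 (lactone ring C3a–O–C4a–C4–C3 fused to the tetrahydrofuran) by hydride opening and removal of the tosyl and benzyl groups.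
3. 20 ⇐ 1,3-dioxan-4-one 17 by disconnecting C4–C5 and C4a–O; one cationic cascade closes the tetrahydrofuran ring first and the lactone ring second.
4. 17 ⇐ syn β-hydroxy acid 14 + formaldehyde; 14 ⇐ Evans syn-aldol (C2–C3 bond, both stereocenters) between styrylacetyl imide 7 and vanillin tosylate 9.
5. 7 ⇐ (E)-4-arylbut-3-enoic acid 4 (Wittig reaction of O-benzylvanillin 1) + (R)-4-benzyloxazolidinone 5.

Key step: step 7

Remark: paraformaldehyde is counted as monomeric formaldehyde; compounds 1, 2, 5, 8 and 15 are taken as purchased; the atom labels of the overview are used throughout.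

**Step 1**
Reactants: 1 4-(benzyloxy)-3-methoxybenzaldehyde; 2 (2-carboxyethyl)triphenylphosphonium bromide
Product: 4 (E)-4-[4-(benzyloxy)-3-methoxyphenyl]but-3-enoic acid, via ylide carboxylate 3 (not isolated)
Conditions: 2, NaN(SiMe3)2 (2.1 equiv), THF, 0 °C; then 1, −78 °C → rt; 1 M HCl
Reagents that add atoms: none
Why: Wittig olefination in which the carboxylate-bearing ylide 3 should give the (E)-β,γ-unsaturated acid, because the internal carboxylate lets the oxaphosphetane equilibrate toward the trans alkene, and any minor (Z)-isomer should be removable by crystallization of the acid.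

**Step 2**
Reactants: 4 (E)-4-[4-(benzyloxy)-3-methoxyphenyl]but-3-enoic acid; 5 (R)-4-benzyl-1,3-oxazolidin-2-one
Product: 7 (4R)-4-benzyl-3-{(E)-4-[4-(benzyloxy)-3-methoxyphenyl]but-3-enoyl}-1,3-oxazolidin-2-one, via mixed pivalic anhydride 6 (not isolated)
Conditions: t-BuCOCl, Et3N, THF, −20 °C; then LiCl, 5, −20 °C → rt
Reagents that add atoms: none
Why: N-acylation of the oxazolidinone through the mixed anhydride, which the LiCl-activated carbamate attacks at the less hindered acyl carbon, while the alkene should stay in the aryl-conjugated β,γ-position under these mild conditions.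

**Step 3**
Reactants: 8 vanillin (4-hydroxy-3-methoxybenzaldehyde)
Product: 9 4-formyl-2-methoxyphenyl 4-methylbenzenesulfonate
Conditions: TsCl, Et3N, DMAP (cat.), CH2Cl2, 0 °C → rt
Reagents that add atoms: 4-methylbenzenesulfonyl chloride, Cc1ccc(S(=O)(=O)Cl)cc1
Why: O-sulfonylation of the phenol, which protects it and makes the future C2 aryl ring electron-poor.

**Step 4**
Reactants: 7 (4R)-4-benzyl-3-{(E)-4-[4-(benzyloxy)-3-methoxyphenyl]but-3-enoyl}-1,3-oxazolidin-2-one; 9 4-formyl-2-methoxyphenyl 4-methylbenzenesulfonate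
Product: 12 (4R)-4-benzyl-3-{(2R,3R)-2-[(E)-2-(4-benzyloxy-3-methoxyphenyl)ethenyl]-3-hydroxy-3-[3-methoxy-4-(tosyloxy)phenyl]propanoyl}-1,3-oxazolidin-2-one, via boron Z-enolate 10 (not isolated), via boron aldolate 11 (not isolated)
Conditions: Bu2BOTf, i-Pr2NEt, CH2Cl2, −78 → 0 °C; then 9, −78 → 0 °C; pH 7 buffer, MeOH, 30% H2O2, 0 °C
Reagents that add atoms: none
Why: Evans syn-aldol reaction in which the (Z)-boron dienolate 10 should add through its α-carbon in a Zimmerman–Traxler chair, the aldehyde approaching the face away from the benzyl group of the (R)-auxiliary, which sets both new stereocenters as the (2R,3R)-syn adduct (tetrahydrofuran atoms C3 and C2).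

**Step 5**
Reactants: 12 the syn-aldol imide
Product: 14 (2R,3R)-2-[(E)-2-(4-benzyloxy-3-methoxyphenyl)ethenyl]-3-hydroxy-3-[3-methoxy-4-(tosyloxy)phenyl]propanoic acid, via peroxy acid 13 (not isolated)
Conditions: LiOH, 30% H2O2, THF/H2O (3:1), 0 °C; then aq. Na2SO3; 1 M HCl to pH 3
Reagents that add atoms: hydrogen peroxide, OO
Why: auxiliary cleavage by lithium hydroperoxide, which attacks the exocyclic imide carbonyl selectively and whose percarboxylate 13 is reduced by sulfite, while the aryl sulfonate and both stereocenters should be untouched at 0 °C.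

**Step 6**
Reactants: 14 the syn β-hydroxy acid; 15 paraformaldehyde (as formaldehyde)
Product: 17 (5R,6R)-5-[(E)-2-(4-benzyloxy-3-methoxyphenyl)ethenyl]-6-[3-methoxy-4-(tosyloxy)phenyl]-1,3-dioxan-4-one (5,6-cis), via hemiacetal 16 (not isolated)
Conditions: (CH2O)n, TsOH·H2O (cat.), benzene, reflux, Dean–Stark
Reagents that add atoms: none
Why: acid-catalysed acetalization in which the secondary hydroxyl adds to formaldehyde to give hemiacetal 16 and the carboxyl group closes the six-membered acylal with azeotropic loss of water, no stereocenter being formed, while the tosyloxy-deactivated benzylic C–O bond should resist ionization.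

**Step 7**
Reactants: 17 the 5,6-cis 1,3-dioxan-4-one
Product: 20 (1R,4R,5S,8R)-4-[4-(benzyloxy)-3-methoxyphenyl]-8-[3-methoxy-4-(tosyloxy)phenyl]-3,7-dioxabicyclo[3.3.0]octan-2-one (cis-fused; both aryl groups exo), via oxocarbenium ion 18 (not isolated), via benzylic cation 19 (not isolated)
Conditions: Me3SiOTf (0.5 equiv), 2,6-di-tert-butyl-4-methylpyridine (0.1 equiv), CH2Cl2, −78 → −20 °C; then sat. aq. NaHCO3
Reagents that add atoms: none
Why: Proposed new method: Me3SiOTf silylates the carbonyl oxygen of the acylal, the C5–O(acyl) bond ionizes to the O1=C5H2 oxocarbenium ion 18 carrying a silyl ester on C3, the styrene attacks C5 through C4 (Prins cyclization), and the silyl ester carbonyl oxygen captures the p-benzyloxybenzylic cation 19 at C4a with loss of Me3Si+, which turns the promoter over. The closest known reactions are the Lewis acid Prins cyclization of (E)-4-arylbut-3-en-1-ols with aldehydes to 2,3-disubstituted tetrahydrofurans with capture of the exocyclic benzylic cation, and the Lewis acid opening of 1,3-dioxan-4-ones at the acetal carbon with carboxylate as the leaving group. The tetrahydrofuran closes 5-exo-trig at the alkene (5-endo at the oxocarbenium ion) and the γ-lactone closes 5-exo at the benzylic cation. C4 is controlled by the C3 carboxyl group, since only the rotamer that places C4a cis to C3a lets the carboxyl oxygen assist and trap while the trans cation can revert by retro-Prins fragmentation; C4a is controlled by anti addition of C5 and oxygen across the (E)-alkene, which puts the aryl group on the exo face, also the more stable position should the benzylic C–O bond re-ionize. The step needs attack through C4 and not C4a, secured by the p-benzyloxy ring that stabilizes a cation only at C4a, and it needs the C2–O1 bond to stay intact (no benzylic ionization, no 2-oxonia-Cope transfer), secured by the electron-poor tosyloxy ring on C2.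

**Step 8**
Reactants: 20 the bicyclic lactone
Product: 21 {(2R,3S,4S)-4-[(R)-(4-benzyloxy-3-methoxyphenyl)(hydroxy)methyl]-2-[3-methoxy-4-(tosyloxy)phenyl]tetrahydrofuran-3-yl}methanol
Conditions: LiAlH4, THF, 0 °C; then H2O, 15% aq. NaOH
Reagents that add atoms: none
Why: LiAlH4 reduction of the γ-lactone to the 1,4-diol, which cleaves only the acyl C–O bond so that C4a keeps its configuration, while the benzyl ether is inert and any early loss of the aryl sulfonate would only anticipate step 9.

**Step 9**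
Reactants: 21 the diol tosylate
Product: 22 {(2R,3S,4S)-4-[(R)-(4-benzyloxy-3-methoxyphenyl)(hydroxy)methyl]-2-(4-hydroxy-3-methoxyphenyl)tetrahydrofuran-3-yl}methanol
Conditions: KOH, MeOH/H2O (4:1), 65 °C; then 0.5 M HCl to pH 7, 0 °C
Reagents that add atoms: none
Why: alkaline cleavage of the aryl sulfonate by hydroxide attack at sulfur, which leaves the benzyl ether, the alcohols and the tetrahydrofuran untouched, the neutral work-up avoiding acid-induced ionization at C4a.

**Step 10**
Reactants: 22 the monobenzyl ether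
Product: 23 (2R,3S,4S)-4-[(R)-hydroxy(4-hydroxy-3-methoxyphenyl)methyl]-2-(4-hydroxy-3-methoxyphenyl)-3-(hydroxymethyl)tetrahydrofuran (target)
Conditions: H2 (1 atm), 10% Pd/C, EtOAc, rt
Reagents that add atoms: none
Why: catalytic hydrogenolysis of the aryl benzyl ether, which under neutral conditions at room temperature should be much faster than cleavage of the two secondary benzylic C–O bonds, so the reaction is stopped after uptake of one equivalent of hydrogen.

**Compound list**

1 | 4-(benzyloxy)-3-methoxybenzaldehyde | COc1cc(C=O)ccc1OCc1ccccc1 | starting material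
2 | (2-carboxyethyl)triphenylphosphonium bromide | OC(=O)CC[P+](c1ccccc1)(c1ccccc1)c1ccccc1.[Br-] | starting material
3 | sodium 3-(triphenylphosphoranylidene)propanoate (ylide carboxylate) | [Na+].[O-]C(=O)CC=P(c1ccccc1)(c1ccccc1)c1ccccc1 | intermediate (not isolated)
4 | (E)-4-[4-(benzyloxy)-3-methoxyphenyl]but-3-enoic acid | COc1cc(/C=C/CC(=O)O)ccc1OCc1ccccc1 | intermediate
5 | (R)-4-benzyl-1,3-oxazolidin-2-one | O=C1N[C@H](Cc2ccccc2)CO1 | starting material
6 | mixed anhydride of 4 with pivalic acid | COc1cc(/C=C/CC(=O)OC(=O)C(C)(C)C)ccc1OCc1ccccc1 | intermediate (not isolated)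
7 | (4R)-4-benzyl-3-{(E)-4-[4-(benzyloxy)-3-methoxyphenyl]but-3-enoyl}-1,3-oxazolidin-2-one | COc1cc(/C=C/CC(=O)N2[C@H](Cc3ccccc3)COC2=O)ccc1OCc1ccccc1 | intermediate
8 | vanillin | COc1cc(C=O)ccc1O | starting material
9 | 4-formyl-2-methoxyphenyl 4-methylbenzenesulfonate | COc1cc(C=O)ccc1OS(=O)(=O)c1ccc(C)cc1 | intermediate
10 | dibutylboron (1Z,3E)-dienolate of 7 | CCCCB(CCCC)O/C(=C\C=C\c1ccc(OCc2ccccc2)c(OC)c1)N1[C@H](Cc2ccccc2)COC1=O | intermediate (not isolated)
11 | O-dibutylboryl aldolate of 12 | O=C(N1[C@H](Cc2ccccc2)COC1=O)[C@H](/C=C/c1ccc(OCc2ccccc2)c(OC)c1)[C@@H](OB(CCCC)CCCC)c1ccc(OS(=O)(=O)c2ccc(C)cc2)c(OC)c1 | intermediate (not isolated)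
12 | (4R)-4-benzyl-3-{(2R,3R)-2-[(E)-2-(4-benzyloxy-3-methoxyphenyl)ethenyl]-3-hydroxy-3-[3-methoxy-4-(tosyloxy)phenyl]propanoyl}-1,3-oxazolidin-2-one | O=C(N1[C@H](Cc2ccccc2)COC1=O)[C@H](/C=C/c1ccc(OCc2ccccc2)c(OC)c1)[C@@H](O)c1ccc(OS(=O)(=O)c2ccc(C)cc2)c(OC)c1 | intermediate
13 | peroxy acid corresponding to 14 | OOC(=O)[C@H](/C=C/c1ccc(OCc2ccccc2)c(OC)c1)[C@@H](O)c1ccc(OS(=O)(=O)c2ccc(C)cc2)c(OC)c1 | intermediate (not isolated)
14 | (2R,3R)-2-[(E)-2-(4-benzyloxy-3-methoxyphenyl)ethenyl]-3-hydroxy-3-[3-methoxy-4-(tosyloxy)phenyl]propanoic acid | OC(=O)[C@H](/C=C/c1ccc(OCc2ccccc2)c(OC)c1)[C@@H](O)c1ccc(OS(=O)(=O)c2ccc(C)cc2)c(OC)c1 | intermediate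
15 | paraformaldehyde (as formaldehyde) | C=O | starting material
16 | 3-O-(hydroxymethyl) hemiacetal of 14 | OC(=O)[C@H](/C=C/c1ccc(OCc2ccccc2)c(OC)c1)[C@@H](OCO)c1ccc(OS(=O)(=O)c2ccc(C)cc2)c(OC)c1 | intermediate (not isolated)
17 | (5R,6R)-5-[(E)-2-(4-benzyloxy-3-methoxyphenyl)ethenyl]-6-[3-methoxy-4-(tosyloxy)phenyl]-1,3-dioxan-4-one | O=C1OCO[C@@H](c2ccc(OS(=O)(=O)c3ccc(C)cc3)c(OC)c2)[C@H]1/C=C/c1ccc(OCc2ccccc2)c(OC)c1 | intermediate
18 | O1-methylene oxocarbenium triflate with trimethylsilyl ester on C3 | C=[O+][C@@H](c1ccc(OS(=O)(=O)c2ccc(C)cc2)c(OC)c1)[C@@H](/C=C/c1ccc(OCc2ccccc2)c(OC)c1)C(=O)O[Si](C)(C)C.[O-]S(=O)(=O)C(F)(F)F | intermediate (not isolated)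
19 | C4a benzylic cation (triflate) of the 2,3-trans-3,4-cis tetrahydrofuran trimethylsilyl ester | C[Si](C)(C)OC(=O)[C@@H]1[C@H]([CH+]c2ccc(OCc3ccccc3)c(OC)c2)CO[C@H]1c1ccc(OS(=O)(=O)c2ccc(C)cc2)c(OC)c1.[O-]S(=O)(=O)C(F)(F)F | intermediate (not isolated)
20 | (1R,4R,5S,8R)-4-[4-(benzyloxy)-3-methoxyphenyl]-8-[3-methoxy-4-(tosyloxy)phenyl]-3,7-dioxabicyclo[3.3.0]octan-2-one | COc1cc([C@@H]2OC(=O)[C@@H]3[C@H]2CO[C@H]3c4ccc(OS(=O)(=O)c5ccc(C)cc5)c(OC)c4)ccc1OCc1ccccc1 | intermediate
21 | {(2R,3S,4S)-4-[(R)-(4-benzyloxy-3-methoxyphenyl)(hydroxy)methyl]-2-[3-methoxy-4-(tosyloxy)phenyl]tetrahydrofuran-3-yl}methanol | COc1cc([C@H](O)[C@@H]2CO[C@@H](c3ccc(OS(=O)(=O)c4ccc(C)cc4)c(OC)c3)[C@@H]2CO)ccc1OCc1ccccc1 | intermediate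
22 | {(2R,3S,4S)-4-[(R)-(4-benzyloxy-3-methoxyphenyl)(hydroxy)methyl]-2-(4-hydroxy-3-methoxyphenyl)tetrahydrofuran-3-yl}methanol | COc1cc([C@H](O)[C@@H]2CO[C@@H](c3ccc(O)c(OC)c3)[C@@H]2CO)ccc1OCc1ccccc1 | intermediate
23 | (2R,3S,4S)-4-[(R)-hydroxy(4-hydroxy-3-methoxyphenyl)methyl]-2-(4-hydroxy-3-methoxyphenyl)-3-(hydroxymethyl)tetrahydrofuran | COc1cc([C@H](O)[C@@H]2CO[C@@H](c3ccc(O)c(OC)c3)[C@@H]2CO)ccc1O | target

**Step count and risks**

Total step count: 10. Longest linear sequence: 9 steps (1, 2, 4, 5, 6, 7, 8, 9, 10, from aldehyde 1); step 3 is a one-step branch.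

Steps most likely to fail:

Step 7. After ionization the acylal may simply re-close, or the C–C bond may form on the alkene face that places C4a trans to the carboxyl group, so that the cation is not captured and is drained by elimination or oligomerization.

Step 6. At reflux under Brønsted acid the hemiacetal may ionize and cyclize onto the styrene prematurely, or the β-hydroxy acid may dehydrate or undergo retro-aldol cleavage before the acylal closes. The fallback is an aprotic silyl-transfer acetalization at low temperature. It sets out from 14, which is silylated on both oxygens (Me3SiCl, Et3N, CH2Cl2) to the bis(trimethylsilyl) derivative F1. F1 is treated at −78 °C in CH2Cl2 with monomeric formaldehyde (from thermal cracking of 15) and a trace of Me3SiOTf and quenched cold with pyridine. This known silyl ether/silyl ester acetalization releases hexamethyldisiloxane and comes back to the route at 17.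

Step 4. The aryl-conjugated boron dienolate may react sluggishly or partly through its γ-carbon, and retro-aldol cleavage on work-up may erode regio- and diastereoselectivity. The fallback installs the aryl group on the alkene after the aldol. It sets out from auxiliary 5, which is acylated (n-BuLi, crotonyl chloride, THF, −78 °C) to the N-crotonyl imide F2. Deconjugative enolization of F2 (Bu2BOTf, Et3N) and the well-precedented syn-aldol with aldehyde 9 give the α-vinyl aldol F3. Separately, aldehyde 1 is methylenated (Ph3PCH3Br, KOt-Bu, THF) to the styrene F4. Cross-metathesis of F3 with excess F4 (second-generation Hoveyda–Grubbs catalyst, CH2Cl2, 40 °C) should give the (E)-styryl aldol and comes back to the route at 12.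

**Further compounds**

F1 | step 6 | trimethylsilyl (2R,3R)-2-[(E)-2-(4-benzyloxy-3-methoxyphenyl)ethenyl]-3-[3-methoxy-4-(tosyloxy)phenyl]-3-(trimethylsilyloxy)propanoate | C[Si](C)(C)OC(=O)[C@H](/C=C/c1ccc(OCc2ccccc2)c(OC)c1)[C@@H](O[Si](C)(C)C)c1ccc(OS(=O)(=O)c2ccc(C)cc2)c(OC)c1
F2 | step 4 | (4R)-4-benzyl-3-[(E)-but-2-enoyl]-1,3-oxazolidin-2-one | C/C=C/C(=O)N1[C@H](Cc2ccccc2)COC1=O
F3 | step 4 | (4R)-4-benzyl-3-{(2R,3R)-2-ethenyl-3-hydroxy-3-[3-methoxy-4-(tosyloxy)phenyl]propanoyl}-1,3-oxazolidin-2-one | O=C(N1[C@H](Cc2ccccc2)COC1=O)[C@H](C=C)[C@@H](O)c1ccc(OS(=O)(=O)c2ccc(C)cc2)c(OC)c1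
F4 | step 4 | 1-(benzyloxy)-4-ethenyl-2-methoxybenzene | C=Cc1ccc(OCc2ccccc2)c(OC)c1
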